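**Strategy.** The route rests on cutting C1–C10 of the ten-membered carbocycle. C1 (hemiketal) and C8 (acyloxy) stand 1,4 across C10–C9, with the C10 methyl β to C8. A carbene-catalysed Stetter addition of a C1 acyl anion equivalent to a C8 crotonyl ketone therefore forms that bond, closes the carbocycle, sets C10, and lets the C4 hydroxyl re-close the oxolane ring as the C1–O–C4 bridged hemiketal, all in one operation. The precursor is a C1 lactol whose quaternary C4 is tethered through C5 to a 6-methoxybutenolide (C6, C7, C11, C12) carrying the crotonyl ketone at C7 and the acetoxymethyl group at C11.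

Key step: step 18

Remark 1: atom numbers follow the germacrane-type skeleton of the target (C1 hemiketal carbon, C4 quaternary ether carbon, C6 enol-lactone carbon, C8 acyloxy carbon, C12 lactone carbonyl, C13 acetoxymethyl carbon).
Remark 2: the C1 methyl acetals and the C1 lactol are anomeric mixtures and are written without a C1 descriptor; C6 of the pseudo-ester is carried as the separated (6R) epimer and is erased in the last step.
Remark 3: C4 comes from a catalytic asymmetric epoxidation, so the enantiopurity of the target is that of step 1; (E)-1-bromoprop-1-ene and (tert-butyldimethylsilyloxy)acetaldehyde are assumed to be purchasable.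

**Fragment A: C1–C6 alkyne**

Step 1
Reactants: 1 geraniol
Product: 2 (2S,3S)-2,3-epoxygeraniol
Conditions: Ti(OiPr)4 (5 mol %), L-(+)-diethyl tartrate (6 mol %), t-BuOOH, 4 Å MS, CH2Cl2, −20 °C
Reagents that add atoms: tert-butyl hydroperoxide, CC(C)(C)OO
Why: Sharpless asymmetric epoxidation acts only on the allylic alcohol, and the L-(+)-tartrate titanium complex delivers oxygen to the face that gives the (2S,3S) epoxide, whose C3 becomes C4 of the target.

Step 2
Reactants: 2 (2S,3S)-2,3-epoxygeraniol
Product: 3 (2R,3S)-2-(chloromethyl)-3-methyl-3-(4-methylpent-3-en-1-yl)oxirane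
Conditions: PPh3, CCl4, NaHCO3, reflux
Reagents that add atoms: carbon tetrachloride, ClC(Cl)(Cl)Cl
Why: Appel chlorination converts the primary alcohol into the chloride under neutral conditions that leave the epoxide and both stereocentres untouched.

Step 3
Reactants: 3 epoxy chloride
Product: 4 (3S)-3,7-dimethyloct-6-en-1-yn-3-ol
Conditions: LDA (3.3 equiv), THF, −78 to −30 °C; H2O
Reagents that add atoms: none
Why: Base-induced double elimination of the 2,3-epoxy chloride (epoxide-opening β-elimination, then dehydrochlorination of the chloroalkene) gives the tertiary propargylic alcohol, and because the C–O bond at the quaternary carbon is never broken its configuration is retained.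

Step 4
Reactants: 4 (3S)-3,7-dimethyloct-6-en-1-yn-3-ol
Product: 6 (2S)-2-ethynyl-5-methoxy-2-methyloxolane (both anomers), via lactol 5 (not isolated)
Conditions: O3, CH2Cl2/MeOH (4:1), −78 °C; Me2S; then TsOH·H2O (cat.), rt
Reagents that add atoms: ozone, [O-][O+]=O; methanol, CO
Why: Ozonolysis cleaves the electron-rich trisubstituted alkene much faster than the terminal alkyne, the 4-hydroxy aldehyde closes to lactol 5, and Fischer acetalisation in methanol stores C1 at the aldehyde oxidation level so that no late lactone reduction is needed.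

**Fragment B: C7, C8, C11–C13 enol triflate**

Step 5
Reactants: 7 methyl 3-hydroxypropanoate
Product: 8 methyl 3-[(tert-butyldimethylsilyl)oxy]propanoate
Conditions: TBSCl, imidazole, DMF, rt
Reagents that add atoms: tert-butyldimethylsilyl chloride, CC(C)(C)[Si](C)(C)Cl
Why: Standard silylation of a primary alcohol gives an ether that survives enolate chemistry and is later removed by acidic methanol.

Step 6
Reactants: 9 4-methoxybenzyl alcohol; 10 2-chloro-N-methoxy-N-methylacetamide
Product: 11 N-methoxy-2-[(4-methoxybenzyl)oxy]-N-methylacetamide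
Conditions: NaH, THF, 0 °C to rt
Reagents that add atoms: none
Why: Williamson ether synthesis, in which the sodium alkoxide of 9 displaces the activated α-chloride of the amide.

Step 7
Reactants: 8 silyloxy ester; 11 N-methoxy-N-methylamide
Product: 12 methyl 2-{[(tert-butyldimethylsilyl)oxy]methyl}-4-[(4-methoxybenzyl)oxy]-3-oxobutanoate (racemic)
Conditions: LDA (1.1 equiv), THF, −78 °C; then 11, −78 to −40 °C; H2O
Reagents that add atoms: none
Why: Crossed Claisen-type C-acylation of the lithium ester enolate stops at the chelated tetrahedral adduct of the N-methoxy-N-methylamide, so the β-keto ester is released only on work-up and the cold enolate does not eliminate silanolate.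

Step 8
Reactants: 12 β-keto ester
Product: 13 methyl (2Z)-2-{[(tert-butyldimethylsilyl)oxy]methyl}-4-[(4-methoxybenzyl)oxy]-3-{[(trifluoromethyl)sulfonyl]oxy}but-2-enoate
Conditions: NaH, THF, 0 °C; PhNTf2, 0 °C to rt
Reagents that add atoms: N-phenylbis(trifluoromethanesulfonimide), O=S(=O)(N(c1ccccc1)S(=O)(=O)C(F)(F)F)C(F)(F)F
Why: O-Triflation of the sodium enolate, held in the chelated U-shape between ketone and ester oxygens, gives the enol triflate with OTf cis to the ester (Z), the geometry the later lactonisation needs.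

**Assembly of the Stetter precursor**

Step 9
Reactants: 13 enol triflate; 6 alkyne acetal
Product: 14 methyl (2E)-2-{[(tert-butyldimethylsilyl)oxy]methyl}-3-{[(4-methoxybenzyl)oxy]methyl}-5-[(2S)-5-methoxy-2-methyloxolan-2-yl]pent-2-en-4-ynoate (ester and alkyne cis)
Conditions: PdCl2(PPh3)2 (5 mol %), CuI (10 mol %), i-Pr2NH, THF, rt
Reagents that add atoms: none
Why: Sonogashira coupling of the electron-poor enol triflate with the terminal alkyne proceeds with retention of alkene geometry and joins C6 to C7.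

Step 10
Reactants: 14 enyne ester
Product: 16 (5Z)-3-{[(tert-butyldimethylsilyl)oxy]methyl}-4-{[(4-methoxybenzyl)oxy]methyl}-5-{[(2S)-5-methoxy-2-methyloxolan-2-yl]methylidene}furan-2(5H)-one, via enynoic acid 15 (not isolated)
Conditions: LiOH·H2O, THF/MeOH/H2O, 40 °C; AcOH to pH 6; then AgNO3 (10 mol %), acetone, rt, dark
Reagents that add atoms: lithium hydroxide, [Li+].[OH-]
Why: Saponification frees the acid cis to the alkyne, and silver-catalysed 5-exo-dig lactonisation (anti oxymetalation, then protodemetalation) gives the (Z)-ylidenebutenolide, the 6-endo mode being disfavoured because it would attack the alkyne carbon next to the quaternary C4; this places the C6 oxygen regioselectively.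

Step 11
Reactants: 16 ylidenebutenolide
Product: 18 (5R)-3-(hydroxymethyl)-5-methoxy-4-{[(4-methoxybenzyl)oxy]methyl}-5-{[(2S)-5-methoxy-2-methyloxolan-2-yl]methyl}furan-2(5H)-one, via hydroxybutenolide 17 (not isolated)
Conditions: LiOH (1.1 equiv), THF/H2O, 0 °C; AcOH to pH 5; then MeOH, CSA (10 mol %), rt; separation of the C6 epimers
Reagents that add atoms: lithium hydroxide, [Li+].[OH-]; methanol, CO
Why: Hydroxide opens the enol lactone to the (Z)-4-oxo-2-enoic acid, which exists as the cyclic 6-hydroxybutenolide 17, and acid-catalysed pseudo-esterification in methanol installs the C6 methoxy ketal while cleaving the primary silyl ether; C6 forms as both epimers, which are separated, the (6S) epimer being re-equilibrated under the same conditions.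

Step 12
Reactants: 18 pseudo-ester alcohol
Product: 19 [(5R)-5-methoxy-4-{[(4-methoxybenzyl)oxy]methyl}-5-{[(2S)-5-methoxy-2-methyloxolan-2-yl]methyl}-2-oxo-2,5-dihydrofuran-3-yl]methyl acetate
Conditions: Ac2O, pyridine, DMAP (cat.), CH2Cl2, 0 °C
Reagents that add atoms: acetic anhydride, CC(=O)OC(C)=O
Why: Acetylation of the only free hydroxyl installs the C13 acetate of the target before any carbonyl chemistry at C8.

Step 13
Reactants: 19 acetate
Product: 20 [(5R)-4-(hydroxymethyl)-5-methoxy-5-{[(2S)-5-methoxy-2-methyloxolan-2-yl]methyl}-2-oxo-2,5-dihydrofuran-3-yl]methyl acetate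
Conditions: DDQ, CH2Cl2/pH 7 buffer (10:1), 0 °C to rt
Reagents that add atoms: none
Why: Oxidative cleavage of the 4-methoxybenzyl ether by DDQ under buffered conditions frees the C8 hydroxyl without touching the acetate, the acetal or the ketal.

Step 14
Reactants: 20 C8 alcohol
Product: 21 [(5R)-4-formyl-5-methoxy-5-{[(2S)-5-methoxy-2-methyloxolan-2-yl]methyl}-2-oxo-2,5-dihydrofuran-3-yl]methyl acetate
Conditions: Dess–Martin periodinane, NaHCO3, CH2Cl2, 0 °C to rt
Reagents that add atoms: none
Why: Dess–Martin oxidation of the primary allylic alcohol under buffered, non-acidic conditions gives the C8 aldehyde.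

Step 15
Reactants: 21 C8 aldehyde; 22 (E)-1-bromoprop-1-ene
Product: 23 [(5R)-4-[(2E)-1-hydroxybut-2-en-1-yl]-5-methoxy-5-{[(2S)-5-methoxy-2-methyloxolan-2-yl]methyl}-2-oxo-2,5-dihydrofuran-3-yl]methyl acetate (both C8 epimers)
Conditions: CrCl2 (4 equiv), NiCl2 (2 mol %), DMF, rt
Reagents that add atoms: none
Why: Nozaki–Hiyama–Kishi addition of the alkenylchromium reagent is chemoselective for the aldehyde in the presence of acetate and lactone and retains the E geometry of the bromide; the new C8 carbinol forms as both epimers and is oxidised in the next step.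

Step 16
Reactants: 23 allylic alcohol
Product: 24 [(5R)-4-[(2E)-but-2-enoyl]-5-methoxy-5-{[(2S)-5-methoxy-2-methyloxolan-2-yl]methyl}-2-oxo-2,5-dihydrofuran-3-yl]methyl acetate
Conditions: Dess–Martin periodinane, NaHCO3, CH2Cl2, rt
Reagents that add atoms: none
Why: Dess–Martin oxidation of the bis-allylic alcohol gives the (E)-crotonyl ketone, the Stetter acceptor.

Step 17
Reactants: 24 enone acetal
Product: 25 [(5R)-4-[(2E)-but-2-enoyl]-5-{[(2S)-5-hydroxy-2-methyloxolan-2-yl]methyl}-5-methoxy-2-oxo-2,5-dihydrofuran-3-yl]methyl acetate (lactol, both anomers)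
Conditions: AcOH/THF/H2O (3:1:1), 35 °C
Reagents that add atoms: water, O
Why: Mild aqueous acid hydrolyses the ordinary oxolane methyl acetal at C1 far faster than the C6 methoxy ketal, whose oxocarbenium ion is destabilised by the lactone acyl group and the electron-poor alkene, so the lactol is unveiled last under conditions the enone and acetate tolerate.

**Key step and completion**

Step 18
Reactants: 25 lactol precursor
Product: 27 (1R,4S,6R,10R)-13-acetoxy-1-hydroxy-6-methoxy-1,4-epoxygermacr-7(11)-en-8-one 12,6-lactone (bridged hemiketal 8-ketone), via hydroxy diketone 26 (not isolated)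
Conditions: aminoindanol-derived N-C6F5 triazolium tetrafluoroborate (20 mol %), i-Pr2NEt (40 mol %), toluene, 2 mM, 50 °C, 25 added by syringe pump over 12 h
Reagents that add atoms: none
Why: Proposed new method: the triazolylidene adds to the small equilibrium share of the open 4-hydroxy aldehyde of 25, the derived hydroxy-enamine (acyl anion equivalent) adds to C10, the β-carbon of the crotonyl ketone, and collapse of the adduct releases the carbene and diketone 26, whose C4 hydroxyl closes onto the C1 carbonyl to give 27. The closest known reaction is the carbene-catalysed intramolecular Stetter reaction that forms five- and six-membered rings, where lactols have served as masked aldehydes; a ten-membered closure is without precedent. The carbocycle closes by a 10-endo-trig conjugate addition and the oxolane ring is re-formed by a transannular 5-exo-trig hemiketalisation. C10 is set by the chiral carbene, which selects the face of the enone β-carbon (both catalyst enantiomers would be screened), and because C10 is α to the C1 carbonyl of 26 an unwanted epimer can be equilibrated by the amine base through the ketone–hemiketal pair; C1 is dictated by C4, since the C1–O–C4 bridge of the 11-oxabicyclo[6.2.1]undecane can only be cis, so (4S) enforces (1R). The step needs attack at C10 instead of C11 or the C8 carbonyl and ring closure instead of oligomerisation: C11 is fully substituted and its attack would give an eight-membered ring, the C8 carbonyl is shielded by the tetrasubstituted butenolide alkene, the sp3 C6 ketal gives the C5 hinge the flexibility that the planar enol lactone of the target lacks, and high dilution with slow addition suppresses intermolecular reaction.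

Step 19
Reactants: 27 bridged hemiketal 8-ketone
Product: 28 (1R,4S,6R,8S,10R)-13-acetoxy-1,8-dihydroxy-6-methoxy-1,4-epoxygermacr-7(11)-ene 12,6-lactone
Conditions: (R)-2-methyl-CBS-oxazaborolidine (50 mol %), catecholborane (2 equiv), toluene/CH2Cl2, −78 to −40 °C
Reagents that add atoms: none
Why: Corey–Bakshi–Shibata reduction: with the alkenyl C7 as the large and the C9 methylene as the small substituent, the (R)-oxazaborolidine directs hydride to the face that gives the (8S) alcohol, and catecholborane at low temperature reduces neither the lactone, the acetate nor the hemiketal.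

Step 20
Reactants: 29 (tert-butyldimethylsilyloxy)acetaldehyde; 30 ethyl 2-(triphenylphosphoranylidene)propanoate
Product: 31 ethyl (2E)-4-[(tert-butyldimethylsilyl)oxy]-2-methylbut-2-enoate
Conditions: CH2Cl2, rt
Reagents that add atoms: none
Why: Wittig olefination with the stabilised α-methyl ylide gives the trisubstituted (E)-enoate.

Step 21
Reactants: 31 ethyl ester
Product: 32 (2E)-4-[(tert-butyldimethylsilyl)oxy]-2-methylbut-2-enoic acid
Conditions: LiOH, THF/H2O, rt; AcOH to pH 5
Reagents that add atoms: lithium hydroxide, [Li+].[OH-]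
Why: Saponification of the ethyl ester gives the acid without affecting the silyl ether or the alkene geometry.

Step 22
Reactants: 28 C8 alcohol; 32 side-chain acid
Product: 34 8-O-[(2E)-4-(tert-butyldimethylsilyloxy)-2-methylbut-2-enoyl] ester of 28, via mixed anhydride 33 (not isolated)
Conditions: 32, 2,4,6-trichlorobenzoyl chloride, Et3N, THF, rt; then 28, DMAP, toluene, rt
Reagents that add atoms: none
Why: Yamaguchi esterification through mixed anhydride 33 acylates the secondary C8 hydroxyl with retention, while the tertiary bridgehead hemiketal hydroxyl is too hindered to react.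

Step 23
Reactants: 34 silyl-protected ester
Product: 36 (1R,4S,5E,8S,10R)-13-acetoxy-1-hydroxy-8-[(2E)-4-hydroxy-2-methylbut-2-enoyloxy]-1,4-epoxygermacra-5,7(11)-dien-12,6-olide (CNP0154520.2), via desilylated ester 35 (not isolated)
Conditions: TsOH·H2O (20 mol %), MeCN/H2O (20:1), 45 °C
Reagents that add atoms: none
Why: Acid-promoted E1 loss of methanol from the 6-methoxybutenolide (the known dehydration mode of 5-alkyl-5-hydroxy- and 5-alkoxybutenolides to ylidenebutenolides) should give the conjugated C5=C6 enol lactone in the only geometry the bridged ten-membered ring allows, and the same aqueous acid cleaves the primary silyl ether; water keeps the C1 hemiketal from dehydrating.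

**Compound list**

1 | geraniol, (2E)-3,7-dimethylocta-2,6-dien-1-ol | CC(C)=CCC/C(C)=C/CO | starting material
2 | (2S,3S)-2,3-epoxygeraniol | OC[C@@H]1O[C@@]1(C)CCC=C(C)C | intermediate
3 | (2R,3S)-2-(chloromethyl)-3-methyl-3-(4-methylpent-3-en-1-yl)oxirane | ClC[C@@H]1O[C@@]1(C)CCC=C(C)C | intermediate
4 | (3S)-3,7-dimethyloct-6-en-1-yn-3-ol | C#C[C@@](C)(O)CCC=C(C)C | intermediate
5 | (5S)-5-ethynyl-5-methyloxolan-2-ol (lactol, not isolated) | C#C[C@]1(C)CCC(O)O1 | intermediate
6 | (2S)-2-ethynyl-5-methoxy-2-methyloxolane (anomers) | C#C[C@]1(C)CCC(OC)O1 | intermediate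
7 | methyl 3-hydroxypropanoate | OCCC(=O)OC | starting material
8 | methyl 3-[(tert-butyldimethylsilyl)oxy]propanoate | COC(=O)CCO[Si](C)(C)C(C)(C)C | intermediate
9 | 4-methoxybenzyl alcohol | COc1ccc(CO)cc1 | starting material
10 | 2-chloro-N-methoxy-N-methylacetamide | CON(C)C(=O)CCl | starting material
11 | N-methoxy-2-[(4-methoxybenzyl)oxy]-N-methylacetamide | CON(C)C(=O)COCc1ccc(OC)cc1 | intermediate
12 | methyl 2-{[(tert-butyldimethylsilyl)oxy]methyl}-4-[(4-methoxybenzyl)oxy]-3-oxobutanoate (racemic) | COC(=O)C(CO[Si](C)(C)C(C)(C)C)C(=O)COCc1ccc(OC)cc1 | intermediate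
13 | methyl (2Z)-2-{[(tert-butyldimethylsilyl)oxy]methyl}-4-[(4-methoxybenzyl)oxy]-3-{[(trifluoromethyl)sulfonyl]oxy}but-2-enoate | COC(=O)/C(CO[Si](C)(C)C(C)(C)C)=C(\OS(=O)(=O)C(F)(F)F)COCc1ccc(OC)cc1 | intermediate
14 | methyl (2E)-2-{[(tert-butyldimethylsilyl)oxy]methyl}-3-{[(4-methoxybenzyl)oxy]methyl}-5-[(2S)-5-methoxy-2-methyloxolan-2-yl]pent-2-en-4-ynoate | COC(=O)/C(CO[Si](C)(C)C(C)(C)C)=C(\C#C[C@]1(C)CCC(OC)O1)COCc1ccc(OC)cc1 | intermediate
15 | (2E)-2-{[(tert-butyldimethylsilyl)oxy]methyl}-3-{[(4-methoxybenzyl)oxy]methyl}-5-[(2S)-5-methoxy-2-methyloxolan-2-yl]pent-2-en-4-ynoic acid (not isolated) | OC(=O)/C(CO[Si](C)(C)C(C)(C)C)=C(\C#C[C@]1(C)CCC(OC)O1)COCc1ccc(OC)cc1 | intermediate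
16 | (5Z)-3-{[(tert-butyldimethylsilyl)oxy]methyl}-4-{[(4-methoxybenzyl)oxy]methyl}-5-{[(2S)-5-methoxy-2-methyloxolan-2-yl]methylidene}furan-2(5H)-one | O=C1O/C(=C\[C@]2(C)CCC(OC)O2)C(COCc2ccc(OC)cc2)=C1CO[Si](C)(C)C(C)(C)C | intermediate
17 | 3-{[(tert-butyldimethylsilyl)oxy]methyl}-5-hydroxy-4-{[(4-methoxybenzyl)oxy]methyl}-5-{[(2S)-5-methoxy-2-methyloxolan-2-yl]methyl}furan-2(5H)-one (C6 epimers, not isolated) | O=C1OC(O)(C[C@]2(C)CCC(OC)O2)C(COCc2ccc(OC)cc2)=C1CO[Si](C)(C)C(C)(C)C | intermediate
18 | (5R)-3-(hydroxymethyl)-5-methoxy-4-{[(4-methoxybenzyl)oxy]methyl}-5-{[(2S)-5-methoxy-2-methyloxolan-2-yl]methyl}furan-2(5H)-one | O=C1O[C@](OC)(C[C@]2(C)CCC(OC)O2)C(COCc2ccc(OC)cc2)=C1CO | intermediate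
19 | [(5R)-5-methoxy-4-{[(4-methoxybenzyl)oxy]methyl}-5-{[(2S)-5-methoxy-2-methyloxolan-2-yl]methyl}-2-oxo-2,5-dihydrofuran-3-yl]methyl acetate | O=C1O[C@](OC)(C[C@]2(C)CCC(OC)O2)C(COCc2ccc(OC)cc2)=C1COC(C)=O | intermediate
20 | [(5R)-4-(hydroxymethyl)-5-methoxy-5-{[(2S)-5-methoxy-2-methyloxolan-2-yl]methyl}-2-oxo-2,5-dihydrofuran-3-yl]methyl acetate | O=C1O[C@](OC)(C[C@]2(C)CCC(OC)O2)C(CO)=C1COC(C)=O | intermediate
21 | [(5R)-4-formyl-5-methoxy-5-{[(2S)-5-methoxy-2-methyloxolan-2-yl]methyl}-2-oxo-2,5-dihydrofuran-3-yl]methyl acetate | O=C1O[C@](OC)(C[C@]2(C)CCC(OC)O2)C(C=O)=C1COC(C)=O | intermediate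
22 | (E)-1-bromoprop-1-ene | C/C=C/Br | starting material
23 | [(5R)-4-[(2E)-1-hydroxybut-2-en-1-yl]-5-methoxy-5-{[(2S)-5-methoxy-2-methyloxolan-2-yl]methyl}-2-oxo-2,5-dihydrofuran-3-yl]methyl acetate (C8 epimers) | O=C1O[C@](OC)(C[C@]2(C)CCC(OC)O2)C(C(O)/C=C/C)=C1COC(C)=O | intermediate
24 | [(5R)-4-[(2E)-but-2-enoyl]-5-methoxy-5-{[(2S)-5-methoxy-2-methyloxolan-2-yl]methyl}-2-oxo-2,5-dihydrofuran-3-yl]methyl acetate | O=C1O[C@](OC)(C[C@]2(C)CCC(OC)O2)C(C(=O)/C=C/C)=C1COC(C)=O | intermediate
25 | [(5R)-4-[(2E)-but-2-enoyl]-5-{[(2S)-5-hydroxy-2-methyloxolan-2-yl]methyl}-5-methoxy-2-oxo-2,5-dihydrofuran-3-yl]methyl acetate (lactol anomers; Stetter precursor) | C/C=C/C(=O)C1=C(COC(C)=O)C(=O)O[C@]1(OC)C[C@]1(C)CCC(O)O1 | intermediate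
26 | (4S,6R,10R)-13-acetoxy-4-hydroxy-6-methoxygermacr-7(11)-ene-1,8-dione 12,6-lactone (not isolated) | CC(=O)OCC1=C2[C@@](OC)(C[C@](O)(C)CCC(=O)[C@H](C)CC2=O)OC1=O | intermediate
27 | (1R,4S,6R,10R)-13-acetoxy-1-hydroxy-6-methoxy-1,4-epoxygermacr-7(11)-en-8-one 12,6-lactone | CC(=O)OCC1=C2[C@@](OC)(C[C@]3(C)CC[C@@](O)(O3)[C@H](C)CC2=O)OC1=O | intermediate
28 | (1R,4S,6R,8S,10R)-13-acetoxy-1,8-dihydroxy-6-methoxy-1,4-epoxygermacr-7(11)-ene 12,6-lactone | CC(=O)OCC1=C2[C@@](OC)(C[C@]3(C)CC[C@@](O)(O3)[C@H](C)C[C@@H]2O)OC1=O | intermediate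
29 | (tert-butyldimethylsilyloxy)acetaldehyde | O=CCO[Si](C)(C)C(C)(C)C | starting material
30 | ethyl 2-(triphenylphosphoranylidene)propanoate | CCOC(=O)C(C)=P(c1ccccc1)(c1ccccc1)c1ccccc1 | starting material
31 | ethyl (2E)-4-[(tert-butyldimethylsilyl)oxy]-2-methylbut-2-enoate | CCOC(=O)/C(C)=C/CO[Si](C)(C)C(C)(C)C | intermediate
32 | (2E)-4-[(tert-butyldimethylsilyl)oxy]-2-methylbut-2-enoic acid | OC(=O)/C(C)=C/CO[Si](C)(C)C(C)(C)C | intermediate
33 | mixed anhydride of 32 with 2,4,6-trichlorobenzoic acid (not isolated) | O=C(OC(=O)c1c(Cl)cc(Cl)cc1Cl)/C(C)=C/CO[Si](C)(C)C(C)(C)C | intermediate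
34 | 8-O-[(2E)-4-(tert-butyldimethylsilyloxy)-2-methylbut-2-enoyl] ester of 28 | CC(=O)OCC1=C2[C@@](OC)(C[C@]3(C)CC[C@@](O)(O3)[C@H](C)C[C@@H]2OC(=O)/C(C)=C/CO[Si](C)(C)C(C)(C)C)OC1=O | intermediate
35 | 8-O-[(2E)-4-hydroxy-2-methylbut-2-enoyl] ester of 28 (not isolated) | CC(=O)OCC1=C2[C@@](OC)(C[C@]3(C)CC[C@@](O)(O3)[C@H](C)C[C@@H]2OC(=O)/C(C)=C/CO)OC1=O | intermediate
36 | (1R,4S,5E,8S,10R)-13-acetoxy-1-hydroxy-8-[(2E)-4-hydroxy-2-methylbut-2-enoyloxy]-1,4-epoxygermacra-5,7(11)-dien-12,6-olide (CNP0154520.2) | CC(=O)OCC1=C2/C(=C\[C@]3(C)CC[C@@](O)(O3)[C@H](C)C[C@@H]2OC(=O)/C(C)=C/CO)OC1=O | target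

**Step count and risks**

Total steps: 23. Longest linear sequence: 17 (steps 1–4, 9–19, 22, 23).

Steps most likely to fail:

1. Step 18 (Proposed new method). The lactol releases little free aldehyde and the ten-membered transition state is entropically costly, so oligomerisation, catalyst trapping or addition–elimination at the C13 acetate may outrun ring closure. Fallback: the same C1–C10 bond is made with reversed polarity by known reactions. Aldehyde 21 is alkynylated with propyne (Zn(OTf)2, Et3N, toluene) to the propargylic alcohol F1, which Dess–Martin oxidation turns into the ynone F2. Conjugate hydroiodination (NaI, AcOH) gives the (Z)-β-iodoenone F3, and aqueous acetic acid as in step 17 unveils the iodoenone lactol F4. An intramolecular Nozaki–Hiyama–Kishi reaction (CrCl2, NiCl2 cat., DMSO/THF, high dilution) adds the C10 alkenylchromium to the C1 aldehyde and closes the ten-membered ring as the C1 carbinol F5. Dess–Martin oxidation gives the C1 ketone, which the C4 hydroxyl captures as the bridged 9,10-dehydro hemiketal F6. Conjugate reduction of the C9=C10 enone with [(Ph3P)CuH]6, followed by base equilibration at C10 if needed, returns the route at 27.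

2. Step 23. Ionisation at the acyl-deactivated C6 ketal may be slower than ionisation at the C1 hemiketal, so methanol loss may stay incomplete or C10 may epimerise through a transient C1 enol ether. Fallback: an aprotic, silyl-triflate-mediated ketal-to-enol-ether elimination replaces the Brønsted acid. Ester 34 is treated with TMSOTf and i-Pr2NEt (CH2Cl2, −78 to 0 °C), which silylates the C1 hydroxyl in situ and removes methanol as its silyl ether to give the 1-O-trimethylsilyl enol lactone F7. HF·pyridine in THF then removes both silyl groups and returns the route at 36.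

3. Step 19. Hydride delivery may be governed by the conformation of the bridged medium ring and not by the catalyst, giving mainly the C8 epimer, and borane may be consumed by the hemiketal. Fallback: the substrate bias is used and then inverted. Luche reduction of 27 (NaBH4, CeCl3·7H2O, THF/MeOH, −78 °C) gives the 8-epi alcohol F8, and Mitsunobu esterification with acid 32 (PPh3, DIAD, toluene, 0 °C to rt) inverts C8 while installing the side chain, returning the route at 34.

Further compounds
F1 | step 18 | [(5R)-4-(1-hydroxybut-2-yn-1-yl)-5-methoxy-5-{[(2S)-5-methoxy-2-methyloxolan-2-yl]methyl}-2-oxo-2,5-dihydrofuran-3-yl]methyl acetate | O=C1O[C@](OC)(C[C@]2(C)CCC(OC)O2)C(C(O)C#CC)=C1COC(C)=O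
F2 | step 18 | [(5R)-4-(but-2-ynoyl)-5-methoxy-5-{[(2S)-5-methoxy-2-methyloxolan-2-yl]methyl}-2-oxo-2,5-dihydrofuran-3-yl]methyl acetate | O=C1O[C@](OC)(C[C@]2(C)CCC(OC)O2)C(C(=O)C#CC)=C1COC(C)=O
F3 | step 18 | [(5R)-4-[(2Z)-3-iodobut-2-enoyl]-5-methoxy-5-{[(2S)-5-methoxy-2-methyloxolan-2-yl]methyl}-2-oxo-2,5-dihydrofuran-3-yl]methyl acetate | O=C1O[C@](OC)(C[C@]2(C)CCC(OC)O2)C(C(=O)/C=C(/C)I)=C1COC(C)=O
F4 | step 18 | [(5R)-5-{[(2S)-5-hydroxy-2-methyloxolan-2-yl]methyl}-4-[(2Z)-3-iodobut-2-enoyl]-5-methoxy-2-oxo-2,5-dihydrofuran-3-yl]methyl acetate (lactol anomers) | C/C(I)=C/C(=O)C1=C(COC(C)=O)C(=O)O[C@]1(OC)C[C@]1(C)CCC(O)O1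
F5 | step 18 | (4S,6R,9Z)-13-acetoxy-1,4-dihydroxy-6-methoxygermacra-7(11),9-dien-8-one 12,6-lactone (C1 epimers) | CC(=O)OCC1=C2[C@@](OC)(C[C@](O)(C)CCC(O)/C(C)=C\C2=O)OC1=O
F6 | step 18 | (1R,4S,6R,9Z)-13-acetoxy-1-hydroxy-6-methoxy-1,4-epoxygermacra-7(11),9-dien-8-one 12,6-lactone | CC(=O)OCC1=C2[C@@](OC)(C[C@]3(C)CC[C@@](O)(O3)/C(C)=C\C2=O)OC1=O
F7 | step 23 | 1-O-trimethylsilyl 4'-O-tert-butyldimethylsilyl derivative of 36 | CC(=O)OCC1=C2/C(=C\[C@]3(C)CC[C@@](O[Si](C)(C)C)(O3)[C@H](C)C[C@@H]2OC(=O)/C(C)=C/CO[Si](C)(C)C(C)(C)C)OC1=O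
F8 | step 19 | (1R,4S,6R,8R,10R)-13-acetoxy-1,8-dihydroxy-6-methoxy-1,4-epoxygermacr-7(11)-ene 12,6-lactone (8-epimer of 28) | CC(=O)OCC1=C2[C@@](OC)(C[C@]3(C)CC[C@@](O)(O3)[C@H](C)C[C@H]2O)OC1=O
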